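**Structural features**

The target (C36H26O21) is a linear chain of six benzene rings, lettered A to F from the left of the SMILES string, joined by five diaryl ether oxygens and carrying sixteen free phenolic hydroxyl groups; it has no stereocenter and no configurationally stable axis. With each ring numbered from its first ether carbon, the chain is A1–O–B1, B2–O–C1, C4–O–D1, D2–O–E1, E4–O–F1. Rings A, C and E are 2-aryloxyphloroglucinol units: the ether carbon (A1, C4, E4) lies between two hydroxylated carbons (A2/A6, C3/C5, E3/E5), and the oxygen para to it is a free hydroxyl on A4 but an ether oxygen on C1 and E1. Rings B and D are pentaoxygenated, with two neighbouring ether carbons (B1 next to the only ring hydrogen B6, B2 next to B3–OH; D likewise) and hydroxyls on positions 3, 4 and 5; ring F is a 3,4,5-trihydroxyphenyl ether. The free polyphenol is oxidized easily by air, above all in base, so the hydroxyls must stay masked until the last step. The real difficulty lies in the five C–O–C bonds: each joins two electron-rich rings, one end of each (A1, C4, E4, B2, D2) is flanked by two oxygen substituents, and the neighbouring oxygens on B1/B2 and D1/D2 must be told apart. The key step exploits the phloroglucinol pattern of rings A, C and E (ether carbon between two C–OH carbons, third oxygen para): this is exactly what a 2-pyranone bearing an oxygen on C4 and an aryloxymethyl group on C6, a lactonized triketide, gives on Claisen ring closure.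

**Logic of the disconnections**

17 to 16. The ten O–CH3 bonds on A4, B3–B5, D3–D5 and F3–F5 are cut. Methyl ethers are the masks that survive the strongly basic ring-forming step and come directly from the starting materials; the six hydroxyls on A2, A6, C3, C5, E3 and E5 are already free in 16. The forward step must cleave ten alkyl aryl ethers without touching five diaryl ethers.

16 to 15 (key). In each of rings A, C and E the C–C bond between the ether carbon (A1, C4, E4) and one neighbouring hydroxylated carbon is cut, and the oxygen of the other neighbouring hydroxyl is closed onto that carbon as a lactone, so three benzene rings become three 2-pyranones and 15 is an isomer of 16. In one sentence: a tris(2-pyranone) chain 15 is folded by base in one operation into the three phloroglucinol rings. The gain is that the three ether bonds at the doubly flanked carbons A1, C4 and E4 become bonds from a phenol oxygen to an sp3 CH2, and the two bonds at C1 and E1 become vinylogous ester bonds at C4 of a pyranone, so no aryl–oxygen coupling remains. The forward step must close three rings by C-acylation and must not displace the 4-aryloxy groups.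

15 to 14 and 11. The bond from the D2 oxygen to C4 of the pyranone that becomes ring E is cut. A 4-bromo-2-pyranone accepts even a doubly ortho-substituted phenoxide by addition–elimination, and the cut splits off the ring E/F third of the chain. The phenoxide of 14 must attack the bromide of 11 faster than the 4-aryloxy group already present in 14.

14 to 12 (through 13). The D2–O bond is traced back to a D2–CHO bond. The aldehyde is a masked phenol that lets D1 and D2 be differentiated without a protecting group. The oxidation must spare two pyranones and the electron-rich ring B, and the formate must be cleaved without an alcohol or strong base.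

12 to 7 and 10. The bond from the B2 oxygen to C4 of the pyranone that becomes ring C is cut, for the same reason as above. It divides the molecule into the ring A/B part and the ring C/D part. Any exchange of the aryloxy group in the product by the phenoxide of 7 is degenerate.

10 to 2 and 9; 11 to 1 and 9; 9 to 8. The CH2–O bonds to D1 and to F1 are cut, then the C–Br bond of the bromomethyl group. One linchpin, 9, serves both rings C and E. The phenoxide must react at the CH2Br group of 9 and leave the C4 bromide alone.

7 to 5 (through 6), 5 to 2 and 4, 4 to 3. The B2–O bond is again traced to an aldehyde, the CH2–O bond to B1 is cut, then the C–Br bond of the bromomethyl group. The pyranone that becomes ring A carries a methoxy group on C4, which becomes the A4 oxygen, so no selectivity question arises in the alkylation.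

2 to 1. The ring–CHO bond is cut. One formylation turns the ring F building block into the building block for rings B and D; both positions ortho to the hydroxyl of 1 are equivalent, so only one aldehyde can form.

**Other disconnections considered**

Alternative 1: The first plan that comes to mind cuts the five diaryl ether bonds one at a time and makes them by Ullmann couplings of methoxylated phenols with methoxylated aryl bromides. For example, 2,3,4-trimethoxy-6-(2,4,6-trimethoxyphenoxy)phenol A1 and 2-(benzyloxy)-5-bromo-1,3-dimethoxybenzene A2 with CuI and a ligand would give 2-(benzyloxy)-1,3-dimethoxy-5-[2,3,4-trimethoxy-6-(2,4,6-trimethoxyphenoxy)phenoxy]benzene A3, followed by debenzylation and repetition. Every coupling pairs an electron-rich bromide, slow in oxidative addition, with a phenoxide flanked by two oxygens, and this worst case would have to be run five times in series with a protecting-group change between. Rings B and D would also have to enter as halides next to an oxygen on a pentaoxygenated ring, which costs extra steps. The chosen plan makes the same five bonds by SN2 and addition–elimination reactions.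

Alternative 2: The two neighbouring C–O bonds on ring B (and on ring D) could be cut together and the ring introduced as an aryne from 2,3,4-trimethoxy-6-(trimethylsilyl)phenyl trifluoromethanesulfonate A4. A ring A phenoxide should add at B1, the aryne carbon remote from the B3 methoxy group, because the inductive effect of that group stabilizes the aryl anion at B2. No electrophile delivers an aryloxy group to that anion, so it would be trapped with an iodine source to give 2-(2-iodo-3,4,5-trimethoxyphenoxy)-1,3,5-trimethoxybenzene A5. The B2–O bond would then still need an Ullmann coupling at an iodide flanked by two oxygens. The aryne therefore settles one of the two bonds per ring, its precursor takes several steps for each of rings B and D, and protonation of the aryl anion by the phenol competes with the trapping.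

Alternative 3: Rings A, C and E could be cut at two C–C bonds each and made by a 3+3 double Claisen condensation. The dianion of dimethyl 3-oxopentanedioate A6 would be acylated twice by 2-(3,4,5-trimethoxyphenoxy)propanedioyl dichloride A7 to give dimethyl 2,4,6-trihydroxy-5-(3,4,5-trimethoxyphenoxy)benzene-1,3-dicarboxylate A8, followed by hydrolysis and double decarboxylation. This also builds the hindered ether bond on an sp3 carbon, but the new ring arrives with three free hydroxyls of the same kind. The para oxygen, which in rings C and E must be bonded to B2 and D2, cannot be selected, and an alpha-aryloxy malonyl chloride is prone to ketene formation. The pyranone of the chosen plan carries the para oxygen as the aryl ether from the start and needs no decarboxylation.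

Key step: step 11

Remark on the chemistry: the target has no stereocenter and its diaryl ether bonds are taken to rotate freely, so no stereocontrol is needed; compounds 1, 3 and 8 are taken as commercially available.

**Route**

Step 1
Reactants: 1 3,4,5-trimethoxyphenol
Product: 2 6-hydroxy-2,3,4-trimethoxybenzaldehyde
Conditions: MgCl2, Et3N, paraformaldehyde, MeCN, reflux; aq HCl work-up
Reagents that add atoms: paraformaldehyde (as formaldehyde), C=O
Why: Magnesium phenoxide-directed ortho-formylation (Casnati–Skattebøl); the two ortho positions are equivalent and the para position is blocked, so a single aldehyde should form, a second equivalent of formaldehyde serving as the hydride acceptor.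

Step 2
Reactants: 3 4-methoxy-6-methyl-2H-pyran-2-one
Product: 4 6-(bromomethyl)-4-methoxy-2H-pyran-2-one
Conditions: NBS, AIBN (cat.), PhCF3, 80 °C
Reagents that add atoms: N-bromosuccinimide, O=C1CCC(=O)N1Br
Why: Wohl–Ziegler radical bromination at the 6-methyl group, the vinylogous alpha position of the pyranone; radical conditions avoid ionic bromination at C3.

Step 3
Reactants: 2 6-hydroxy-2,3,4-trimethoxybenzaldehyde; 4 6-(bromomethyl)-4-methoxy-2H-pyran-2-one
Product: 5 6-[(2-formyl-3,4,5-trimethoxyphenoxy)methyl]-4-methoxy-2H-pyran-2-one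
Conditions: K2CO3, acetone, rt
Reagents that add atoms: none
Why: Williamson ether synthesis: the phenoxide displaces the primary allylic-type bromide by SN2 and so forms the future A1–O–B1 bond on an sp3 carbon; the weak base at room temperature should not condense the new CH2 group with the neighbouring aldehyde.

Step 4
Reactants: 5 6-[(2-formyl-3,4,5-trimethoxyphenoxy)methyl]-4-methoxy-2H-pyran-2-one
Product: 7 6-[(2-hydroxy-3,4,5-trimethoxyphenoxy)methyl]-4-methoxy-2H-pyran-2-one, via aryl formate 6 (not isolated)
Conditions: mCPBA, CH2Cl2, 0 °C to rt; then 1 M aq HCl (cat.), THF, rt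
Reagents that add atoms: mCPBA, O=C(OO)c1cccc(Cl)c1
Why: Baeyer–Villiger (Dakin-type) oxidation: the electron-rich aryl group migrates to give formate 6, which dilute acid hydrolyzes; this frees the hindered B2 oxygen only after the B1 oxygen has been alkylated.

Step 5
Reactants: 8 4-bromo-6-methyl-2H-pyran-2-one
Product: 9 4-bromo-6-(bromomethyl)-2H-pyran-2-one
Conditions: NBS, AIBN (cat.), PhCF3, 80 °C
Reagents that add atoms: N-bromosuccinimide, O=C1CCC(=O)N1Br
Why: Wohl–Ziegler bromination as in step 2; the vinylic bromide on C4 is inert to the radical chain.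

Step 6
Reactants: 2 6-hydroxy-2,3,4-trimethoxybenzaldehyde; 9 4-bromo-6-(bromomethyl)-2H-pyran-2-one
Product: 10 4-bromo-6-[(2-formyl-3,4,5-trimethoxyphenoxy)methyl]-2H-pyran-2-one
Conditions: K2CO3 (1 equiv), acetone, 0 °C to rt
Reagents that add atoms: none
Why: Williamson ether synthesis forming the future C4–O–D1 bond; SN2 at the primary activated CH2Br by the weakly basic ortho-formyl phenoxide should be faster at 0 °C than addition–elimination at the C4 bromide, which normally needs a more polar medium or warming.

Step 7
Reactants: 1 3,4,5-trimethoxyphenol; 9 4-bromo-6-(bromomethyl)-2H-pyran-2-one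
Product: 11 4-bromo-6-[(3,4,5-trimethoxyphenoxy)methyl]-2H-pyran-2-one
Conditions: K2CO3 (1 equiv), acetone, 0 °C to rt
Reagents that add atoms: none
Why: Williamson ether synthesis forming the future E4–O–F1 bond, with the same site selectivity as in step 6.

Step 8
Reactants: 7 6-[(2-hydroxy-3,4,5-trimethoxyphenoxy)methyl]-4-methoxy-2H-pyran-2-one; 10 4-bromo-6-[(2-formyl-3,4,5-trimethoxyphenoxy)methyl]-2H-pyran-2-one
Product: 12 6-[(2-formyl-3,4,5-trimethoxyphenoxy)methyl]-4-{2,3,4-trimethoxy-6-[(4-methoxy-2-oxo-2H-pyran-6-yl)methoxy]phenoxy}-2H-pyran-2-one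
Conditions: K2CO3, DMF, rt
Reagents that add atoms: none
Why: Vinylogous nucleophilic acyl substitution (conjugate addition–elimination) at C4 of the 4-bromo-2-pyranone; the electrophilic carbon is unhindered and sp2, so the doubly ortho-substituted phenoxide should add readily, forming the future B2–O–C1 bond.

Step 9
Reactants: 12 the bis(pyranone) aldehyde of step 8
Product: 14 6-[(2-hydroxy-3,4,5-trimethoxyphenoxy)methyl]-4-{2,3,4-trimethoxy-6-[(4-methoxy-2-oxo-2H-pyran-6-yl)methoxy]phenoxy}-2H-pyran-2-one, via aryl formate 13 (not isolated)
Conditions: mCPBA, CH2Cl2, 0 °C to rt; then 1 M aq HCl (cat.), THF, rt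
Reagents that add atoms: mCPBA, O=C(OO)c1cccc(Cl)c1
Why: Baeyer–Villiger oxidation as in step 4 frees the D2 oxygen; hydrolysis of formate 13 in aqueous acid, without alcohol or strong base, should spare the 4-aryloxy vinylogous ester.

Step 10
Reactants: 14 the bis(pyranone) phenol of step 9; 11 4-bromo-6-[(3,4,5-trimethoxyphenoxy)methyl]-2H-pyran-2-one
Product: 15 4-{2,3,4-trimethoxy-6-[(4-methoxy-2-oxo-2H-pyran-6-yl)methoxy]phenoxy}-6-{[3,4,5-trimethoxy-2-({2-oxo-6-[(3,4,5-trimethoxyphenoxy)methyl]-2H-pyran-4-yl}oxy)phenoxy]methyl}-2H-pyran-2-one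
Conditions: K2CO3, 11 (1.5 equiv), DMF, rt
Reagents that add atoms: none
Why: Addition–elimination at C4 as in step 8, forming the future D2–O–E1 bond; the bromide of 11 should be displaced far faster than the aryloxy group of the pyranone already present, which is a deactivated vinylogous ester.

Step 11
Reactants: 15 the tris(pyranone) of step 10
Product: 16 deca-O-methyl ether of the target (methoxy on A4, B3, B4, B5, D3, D4, D5, F3, F4, F5; free hydroxyl on A2, A6, C3, C5, E3, E5)
Conditions: KOtBu (12 equiv), THF–t-BuOH (5:1), degassed, 0 to 50 °C; then 1 M aq HCl, 0 °C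
Reagents that add atoms: none
Why: Each 2-pyranone (O1, carbonyl C2, C4 bearing the oxygen substituent, C6 bearing the CH2 group C7) is a lactonized triketide; tert-butoxide adds to the lactone carbonyl C2 and opens the ring to a 3-oxy-5-oxohex-2-enoate dienolate (opening of the C7 anion to a dienylketene would lead to the same product), and the enolate carbon C7, which carries the aryloxy group, attacks the ester carbon in a Claisen (Dieckmann) condensation. Each of rings A, C and E closes through the new C7–C2 bond in the 6-(enolendo)-exo-trig mode, alkoxide is lost and the cyclohexadienone tautomerizes to the resorcinol dianion, which makes C-acylation irreversible whereas O-acylation only returns the pyranone. The closest known reaction type is the alkoxide-induced conversion of 4-methoxy-6-methyl-2-pyranone into 5-methoxyresorcinol, and more generally the Claisen-mode folding of pyranone-masked polyketides into phloroglucinols. Regiochemistry is fixed by the chain: C7 is the only carbon that can reach C2 through a six-membered transition state, so the aryloxy group on C7 ends between the two new hydroxyls and the C4 oxygen ends para to it, as in rings A, C and E. The step needs ring opening at C2 and not substitution at C4, which would expel an aryloxide and cut the chain; tert-butoxide is too bulky to add at C4 beside a doubly ortho-substituted aryloxy group, and excess base keeps unreacted pyranone units as non-electrophilic C7 anions. The aryloxy group on C7 is alpha and not beta to the carbanion and cannot be eliminated, and it makes C7 more acidic than the methyl group of the parent case, so the closure should run at a much lower temperature. No stereocenter is formed.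

Step 12
Reactants: 16 the deca-O-methyl ether of step 11
Product: 17 the target, hexadecahydroxy hexaphenyl pentaether CNP0218077.0
Conditions: BBr3 (excess), CH2Cl2, −78 °C to rt; then H2O, 0 °C, under argon
Reagents that add atoms: none
Why: Lewis acid ether cleavage: BBr3 binds each methoxy oxygen and bromide removes the methyl group by SN2; the diaryl ether oxygens carry no alkyl carbon and should survive, and the free phenols only form borates that hydrolyze on quench.

**Compound list**

1 | 3,4,5-trimethoxyphenol | COc1cc(O)cc(OC)c1OC | starting material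
2 | 6-hydroxy-2,3,4-trimethoxybenzaldehyde | O=Cc1c(O)cc(OC)c(OC)c1OC | intermediate
3 | 4-methoxy-6-methyl-2H-pyran-2-one | COC1=CC(=O)OC(C)=C1 | starting material
4 | 6-(bromomethyl)-4-methoxy-2H-pyran-2-one | COC1=CC(=O)OC(CBr)=C1 | intermediate
5 | 6-[(2-formyl-3,4,5-trimethoxyphenoxy)methyl]-4-methoxy-2H-pyran-2-one | COC1=CC(=O)OC(COc2cc(OC)c(OC)c(OC)c2C=O)=C1 | intermediate
6 | 2,3,4-trimethoxy-6-[(4-methoxy-2-oxo-2H-pyran-6-yl)methoxy]phenyl formate | COC1=CC(=O)OC(COc2cc(OC)c(OC)c(OC)c2OC=O)=C1 | intermediate
7 | 6-[(2-hydroxy-3,4,5-trimethoxyphenoxy)methyl]-4-methoxy-2H-pyran-2-one | COC1=CC(=O)OC(COc2cc(OC)c(OC)c(OC)c2O)=C1 | intermediate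
8 | 4-bromo-6-methyl-2H-pyran-2-one | CC1=CC(Br)=CC(=O)O1 | starting material
9 | 4-bromo-6-(bromomethyl)-2H-pyran-2-one | BrCC1=CC(Br)=CC(=O)O1 | intermediate
10 | 4-bromo-6-[(2-formyl-3,4,5-trimethoxyphenoxy)methyl]-2H-pyran-2-one | BrC1=CC(=O)OC(COc2cc(OC)c(OC)c(OC)c2C=O)=C1 | intermediate
11 | 4-bromo-6-[(3,4,5-trimethoxyphenoxy)methyl]-2H-pyran-2-one | BrC1=CC(=O)OC(COc2cc(OC)c(OC)c(OC)c2)=C1 | intermediate
12 | 6-[(2-formyl-3,4,5-trimethoxyphenoxy)methyl]-4-{2,3,4-trimethoxy-6-[(4-methoxy-2-oxo-2H-pyran-6-yl)methoxy]phenoxy}-2H-pyran-2-one | COC1=CC(=O)OC(COc2cc(OC)c(OC)c(OC)c2OC2=CC(=O)OC(COc3cc(OC)c(OC)c(OC)c3C=O)=C2)=C1 | intermediate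
13 | 2,3,4-trimethoxy-6-[(2-oxo-4-{2,3,4-trimethoxy-6-[(4-methoxy-2-oxo-2H-pyran-6-yl)methoxy]phenoxy}-2H-pyran-6-yl)methoxy]phenyl formate | COC1=CC(=O)OC(COc2cc(OC)c(OC)c(OC)c2OC2=CC(=O)OC(COc3cc(OC)c(OC)c(OC)c3OC=O)=C2)=C1 | intermediate
14 | 6-[(2-hydroxy-3,4,5-trimethoxyphenoxy)methyl]-4-{2,3,4-trimethoxy-6-[(4-methoxy-2-oxo-2H-pyran-6-yl)methoxy]phenoxy}-2H-pyran-2-one | COC1=CC(=O)OC(COc2cc(OC)c(OC)c(OC)c2OC2=CC(=O)OC(COc3cc(OC)c(OC)c(OC)c3O)=C2)=C1 | intermediate
15 | 4-{2,3,4-trimethoxy-6-[(4-methoxy-2-oxo-2H-pyran-6-yl)methoxy]phenoxy}-6-{[3,4,5-trimethoxy-2-({2-oxo-6-[(3,4,5-trimethoxyphenoxy)methyl]-2H-pyran-4-yl}oxy)phenoxy]methyl}-2H-pyran-2-one | COC1=CC(=O)OC(COc2cc(OC)c(OC)c(OC)c2OC2=CC(=O)OC(COc3cc(OC)c(OC)c(OC)c3OC3=CC(=O)OC(COc4cc(OC)c(OC)c(OC)c4)=C3)=C2)=C1 | intermediate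
16 | deca-O-methyl ether of the target (methoxy on A4, B3, B4, B5, D3, D4, D5, F3, F4, F5; hydroxyl on A2, A6, C3, C5, E3, E5) | COc1cc(O)c(Oc2cc(OC)c(OC)c(OC)c2Oc2cc(O)c(Oc3cc(OC)c(OC)c(OC)c3Oc3cc(O)c(Oc4cc(OC)c(OC)c(OC)c4)c(O)c3)c(O)c2)c(O)c1 | intermediate
17 | CNP0218077.0, chain of rings A to F joined A1–O–B1, B2–O–C1, C4–O–D1, D2–O–E1, E4–O–F1 with sixteen free hydroxyls | Oc1cc(O)c(Oc2cc(O)c(O)c(O)c2Oc2cc(O)c(Oc3cc(O)c(O)c(O)c3Oc3cc(O)c(Oc4cc(O)c(O)c(O)c4)c(O)c3)c(O)c2)c(O)c1 | target

**Step count and risks**

Total step count: 12. Longest linear sequence: 8 steps (steps 1, 3, 4, 8, 9, 10, 11, 12).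

Step 11 (key step). The three closures are likely to progress unevenly. In a unit that closes slowly, alkoxide or adventitious hydroxide can add at C4 of a 4-aryloxypyranone and expel the aryloxide, which cuts the chain, and the polyphenolate can be oxidized by traces of air. The fallback is a stagewise closure that never has more than two pyranone units in one operation, caps the new phenols before the next unit is attached, and uses a coupling phenoxide that no longer contains a pyranone. It sets out from 14: the D2 hydroxyl is benzylated (BnBr, K2CO3, DMF) to the benzyl ether of 14 F1. KOtBu as in step 11 should close rings A and C to the tetraol F2. Me2SO4 and K2CO3 in acetone should give the tetra-O-methyl ether F3. Hydrogenolysis (H2, Pd/C) frees the D2 phenol F4. F4 and 11 (K2CO3, DMF) should give the pentaaryl mono(pyranone) F5. KOtBu should close ring E to the tetradeca-O-methyl ether diol F6. BBr3 as in step 12 brings the sequence back to the route at 17.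

Step 6. The site selectivity may be poor: the phenoxide may also attack the C4 bromide of 9, giving mixtures and double substitution. The fallback forms the ether under neutral conditions with no free phenoxide. It sets out from 8: SeO2 in dioxane with heating should oxidize the 6-methyl group to 4-bromo-2-oxo-2H-pyran-6-carbaldehyde F7. NaBH(OAc)3 in THF should give 4-bromo-6-(hydroxymethyl)-2H-pyran-2-one F8. A Mitsunobu reaction of F8 with 2 (PPh3, DIAD, THF) comes back to the route at 10.

Step 8. Attack of the hindered phenoxide may be slow, and on long exposure to base the CH2 group of 10 may condense with its neighbouring aldehyde (aldol closure to a benzofuran). The fallback removes the aldehyde from the basic step. It sets out from 10: HC(OMe)3 and PPTS in CH2Cl2 should give the dimethyl acetal of 10 F9. F9 and 7 (K2CO3, DMF, now with warming if needed) should give the dimethyl acetal of 12 F10. Aqueous HCl in THF returns to the route at 12.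

Step 12. Cleavage of the ten methyl ethers may stop short, and the free polyphenol may be lost to oxidation during purification. The fallback isolates the product as a stable derivative. It sets out from 16: the crude product of the BBr3 treatment is peracetylated (Ac2O, pyridine) to the hexadecaacetate of 17 F11, which can be purified on silica and freed from incompletely demethylated material. Degassed methanol with catalytic HCl then removes the acetates and returns to the route at 17.

**Further compounds**

F1 | step 11 | 6-{[2-(benzyloxy)-3,4,5-trimethoxyphenoxy]methyl}-4-{2,3,4-trimethoxy-6-[(4-methoxy-2-oxo-2H-pyran-6-yl)methoxy]phenoxy}-2H-pyran-2-one | COC1=CC(=O)OC(COc2cc(OC)c(OC)c(OC)c2OC2=CC(=O)OC(COc3cc(OC)c(OC)c(OC)c3OCc3ccccc3)=C2)=C1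
F2 | step 11 | rings A to D tetraol (hydroxyl on A2, A6, C3, C5; benzyloxy on D2; methoxy on A4, B3, B4, B5, D3, D4, D5) | COc1cc(O)c(Oc2cc(OC)c(OC)c(OC)c2Oc2cc(O)c(Oc3cc(OC)c(OC)c(OC)c3OCc3ccccc3)c(O)c2)c(O)c1
F3 | step 11 | tetra-O-methyl ether of F2 | COc1cc(OC)c(Oc2cc(OC)c(OC)c(OC)c2Oc2cc(OC)c(Oc3cc(OC)c(OC)c(OC)c3OCc3ccccc3)c(OC)c2)c(OC)c1
F4 | step 11 | D2 phenol from debenzylation of F3 | COc1cc(OC)c(Oc2cc(OC)c(OC)c(OC)c2Oc2cc(OC)c(Oc3cc(OC)c(OC)c(OC)c3O)c(OC)c2)c(OC)c1
F5 | step 11 | D2 ether of F4 with the 2-oxo-6-[(3,4,5-trimethoxyphenoxy)methyl]-2H-pyran-4-yl group | COc1cc(OC)c(Oc2cc(OC)c(OC)c(OC)c2Oc2cc(OC)c(Oc3cc(OC)c(OC)c(OC)c3OC3=CC(=O)OC(COc4cc(OC)c(OC)c(OC)c4)=C3)c(OC)c2)c(OC)c1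
F6 | step 11 | tetradeca-O-methyl ether of the target with free hydroxyl on E3 and E5 | COc1cc(OC)c(Oc2cc(OC)c(OC)c(OC)c2Oc2cc(OC)c(Oc3cc(OC)c(OC)c(OC)c3Oc3cc(O)c(Oc4cc(OC)c(OC)c(OC)c4)c(O)c3)c(OC)c2)c(OC)c1
F7 | step 6 | 4-bromo-2-oxo-2H-pyran-6-carbaldehyde | O=CC1=CC(Br)=CC(=O)O1
F8 | step 6 | 4-bromo-6-(hydroxymethyl)-2H-pyran-2-one | OCC1=CC(Br)=CC(=O)O1
F9 | step 8 | 4-bromo-6-{[2-(dimethoxymethyl)-3,4,5-trimethoxyphenoxy]methyl}-2H-pyran-2-one | BrC1=CC(=O)OC(COc2cc(OC)c(OC)c(OC)c2C(OC)OC)=C1
F10 | step 8 | 6-{[2-(dimethoxymethyl)-3,4,5-trimethoxyphenoxy]methyl}-4-{2,3,4-trimethoxy-6-[(4-methoxy-2-oxo-2H-pyran-6-yl)methoxy]phenoxy}-2H-pyran-2-one | COC1=CC(=O)OC(COc2cc(OC)c(OC)c(OC)c2OC2=CC(=O)OC(COc3cc(OC)c(OC)c(OC)c3C(OC)OC)=C2)=C1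
F11 | step 12 | hexadecaacetate of the target | CC(=O)Oc1cc(OC(C)=O)c(Oc2cc(OC(C)=O)c(OC(C)=O)c(OC(C)=O)c2Oc2cc(OC(C)=O)c(Oc3cc(OC(C)=O)c(OC(C)=O)c(OC(C)=O)c3Oc3cc(OC(C)=O)c(Oc4cc(OC(C)=O)c(OC(C)=O)c(OC(C)=O)c4)c(OC(C)=O)c3)c(OC(C)=O)c2)c(OC(C)=O)c1
A1 | alternative 1 | 2,3,4-trimethoxy-6-(2,4,6-trimethoxyphenoxy)phenol | COc1cc(OC)c(Oc2cc(OC)c(OC)c(OC)c2O)c(OC)c1
A2 | alternative 1 | 2-(benzyloxy)-5-bromo-1,3-dimethoxybenzene | COc1cc(Br)cc(OC)c1OCc1ccccc1
A3 | alternative 1 | 2-(benzyloxy)-1,3-dimethoxy-5-[2,3,4-trimethoxy-6-(2,4,6-trimethoxyphenoxy)phenoxy]benzene | COc1cc(OC)c(Oc2cc(OC)c(OC)c(OC)c2Oc2cc(OC)c(OCc3ccccc3)c(OC)c2)c(OC)c1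
A4 | alternative 2 | 2,3,4-trimethoxy-6-(trimethylsilyl)phenyl trifluoromethanesulfonate | COc1cc([Si](C)(C)C)c(OS(=O)(=O)C(F)(F)F)c(OC)c1OC
A5 | alternative 2 | 2-(2-iodo-3,4,5-trimethoxyphenoxy)-1,3,5-trimethoxybenzene | COc1cc(OC)c(Oc2cc(OC)c(OC)c(OC)c2I)c(OC)c1
A6 | alternative 3 | dimethyl 3-oxopentanedioate | COC(=O)CC(=O)CC(=O)OC
A7 | alternative 3 | 2-(3,4,5-trimethoxyphenoxy)propanedioyl dichloride | COc1cc(OC(C(Cl)=O)C(Cl)=O)cc(OC)c1OC
A8 | alternative 3 | dimethyl 2,4,6-trihydroxy-5-(3,4,5-trimethoxyphenoxy)benzene-1,3-dicarboxylate | COC(=O)c1c(O)c(C(=O)OC)c(O)c(Oc2cc(OC)c(OC)c(OC)c2)c1O
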